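The amber run, charged with 1.6 M of solid substrate under the same held gas phase, tells me what the violet flask, charged with 0.80 M, holds at 4.0 min, provided I count in M and not in percent.

all flasks: gas phase 40 mM (held)

| flask | solid substrate | remark | time |
|---|---|---|---|
| violet | 0.80 M | the very flask that is asked about, followed so far |  |
| amber | 1.6 M | run made earlier |  |
| flask | 0.80 M |  | 4.0 min |

violet run (percent of the solid substrate charged)

| time / s | target / % | solid substrate / % |
|---|---|---|
| 10.0 | 0 | 96 |
| 12.0 | 0 | 93 |
| 20.0 | 3 | 86 |
| 25.0 | 0 | 86 |
| 40.0 | 3 | 79 |
| 60.0 | 3 | 71 |
| 90.0 | 8 | 57 |

amber run (percent of the solid substrate charged)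

| time / min | target / % | solid substrate / % |
|---|---|---|
| 0.333 | 4 | 93 |
| 0.500 | 1 | 93 |
| 0.667 | 2 | 92 |
| 1.00 | 1 | 85 |
| 1.50 | 6 | 78 |
| 2.50 | 9 | 68 |
| 4.00 | 13 | 56 |

(each reading ± 1.5 percentage points)

- solid substrate is a solid; its amount is given per volume of the solution
- the earlier runs were read with a standard deviation of 1.5 percentage points
- at the start none of the gas phase is in solution
- at the start none of the solid substrate is in solution

- larch: doubling the solubility of the solid substrate, all else as stated
- alder: doubling the transfer coefficient of the gas phase, all else as stated
- ash: doubling the dissolution coefficient of the solid substrate, all else as stated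
- birch: doubling the saturation concentration of gas phase, all else as stated

- target at 4.0 min, in percent of the solid substrate charged
- the change that raises the amount of target at 4.0 min, in percent of the solid substrate charged most ("none" if none brings more than 2 percentage points) (larch / alder / ash / birch / none)
- amount of target at 4.0 min, in percent of the solid substrate charged, after alder

In the first instants violet has lost 0.112 M of solid substrate at 20.0 s, and amber 0.112 M at 0.333 min, while target reads 3% and 4%. In the middle, at 90.0 s, violet has lost 0.344 M, and amber 0.352 M at 1.50 min, although amber's charge is twice violet's. So in these two runs the loss of solid reads as zero order in the charge. Target trails that loss: at 90.0 s violet holds 0.0640 M of target, less than the solid it has lost.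

At the end, amber has lost 0.704 M at 4.00 min, which is less than violet's charge. Violet should therefore keep 0.0960 M of solid at 4.0 min, and that margin is what the reckoning stands on. Amber's 13% is 0.208 M of target. I carry this as the molar target: target per volume of solution at that time, taken over to a charge that still keeps solid then under this gas phase. For violet it gives 26.0%, and since amber's charge is twice violet's, a reading's 1.5 percentage points counts twice on this figure.

The forecast gives 26%, birch as the best change, and 44% after alder, with the ground “Charge therefore doesn't matter”. Its target figure is the same as mine.

The flask gives 28.8%, birch as the best change with a gain of 13 points, and 35.4% after alder, which is 8.6 points below the forecast.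

    gas phase ⇌ dissolved gas, rate k1*(csat - [dissolved gas]) (kL = 0.0720 s⁻¹)
    starting material + dissolved gas → target (k = 0.550 L mol⁻¹ s⁻¹)
    dissolved gas + target → over-reacted product (k = 0.0940 L mol⁻¹ s⁻¹)
    dissolved gas → decomposed reagent (k = 0.0160 s⁻¹)
    starting material ⇌ dormant form (K = 1.50, k = 0.0720 s⁻¹)
    solid substrate ⇌ starting material, rate k6*(cs6 - [starting material]) while solid is left; crystals form when [starting material] > cs6 (solubility = 0.330 M, k = 0.0140 s⁻¹)

The flask keeps 11.9% as solid at 4.00 min, and there the 26.0% from the molar target stands beside the 28.8% found. The neighbour charged with 1.4 M is read at the same time, and the same 0.208 M gives it 14.9%. There [dissolved gas] is 0.0139 M, equal to the flask's 0.0139 M, and the neighbour stands at 16.5% of target with 49.7% of its charge still solid.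

The earlier runs and the new flask were generated by integration on assumed constants.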